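**Retrosynthetic overview**

1. Baeomycesic acid 23 comes from aldehyde 22 by hydrogenolysis of the benzyl ester and benzyl ether of ring B; 22 comes from the benzannulation product 20 by desilylation and oxidation of the C3 CH2O group of ring A.
2. Ring A of 20 is cut at C2–C3, C4–C5 and C1–C2 (Danheiser benzannulation) into diazo enone 12 and ynol ether 16. 12 supplies C5, C6 with its CH3, and C1 with the depside C(=O)–O already attached to ring B; its ketene carbon becomes C2–OH. 16 supplies C3 with the masked formyl carbon and C4 with OMe.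
3. 12 is made from methyl ketone 10 by detrifluoroacetylative diazo transfer, because diazomethane would add as a dipole to the fumarate-like alkene of an acid chloride. 10 is the ester of ring-B phenol 5 with the E keto acid 9, made by Wittig reaction of biacetyl.
4. Ring order: ring B is bought as atraric acid and only re-protected (steps 1–4); ring A is the only ring formed, in step 10.
5. The strategy rests on ring A being a resorcinol monomethyl ether with C1 (depside carbonyl), C2 (free OH), C3 (formyl carbon), C4 (OMe), C5 (H) and C6 (CH3) in exactly the order that a vinylketene and an alkoxyalkyne deliver.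

Key step: step 10

Remark: baeomycesic acid has no stereocentre and no stereogenic axis, so the "single enantiomer" is simply the constitution given; the only stereochemical element in the route is the 2E geometry of the enoate in 8–12.

**Route**

Step 1
Reactants: 1 atraric acid (methyl 2,4-dihydroxy-3,6-dimethylbenzoate)
Product: 2 methyl 2-hydroxy-3,6-dimethyl-4-(tosyloxy)benzoate
Conditions: TsCl (1.05 equiv), K2CO3, acetone, reflux
Reagents that add atoms: p-toluenesulfonyl chloride, Cc1ccc(cc1)S(=O)(=O)Cl
Why: Selective O-sulfonylation; the 4-OH is the only phenol not tied up in a hydrogen bond to the ester carbonyl, while the 2-OH is chelated and flanked on both sides, so only the 4-OH should react.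

Step 2
Reactants: 2 methyl 2-hydroxy-3,6-dimethyl-4-(tosyloxy)benzoate
Product: 3 methyl 2-(benzyloxy)-3,6-dimethyl-4-(tosyloxy)benzoate
Conditions: BnBr (1.3 equiv), K2CO3, cat. Bu4NI, DMF, 60 °C
Reagents that add atoms: benzyl bromide, BrCc1ccccc1
Why: Williamson etherification of the remaining chelated phenol; the aryl sulfonate and the methyl ester are inert to carbonate in dry DMF.

Step 3
Reactants: 3 methyl 2-(benzyloxy)-3,6-dimethyl-4-(tosyloxy)benzoate
Product: 4 2-(benzyloxy)-4-hydroxy-3,6-dimethylbenzoic acid
Conditions: KOH (excess), DMSO/H2O, 90 °C; then cold dilute HCl to pH 3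
Reagents that add atoms: potassium hydroxide, [K+].[OH-]
Why: Hydroxide in aqueous DMSO should both saponify the di-ortho-substituted methyl ester and cleave the aryl sulfonate at sulfur, the benzyl ether being inert; a methanol-free medium avoids O-methylation by methyl tosylate, and cold acidification avoids decarboxylation.

Step 4
Reactants: 4 2-(benzyloxy)-4-hydroxy-3,6-dimethylbenzoic acid
Product: 5 benzyl 2-(benzyloxy)-4-hydroxy-3,6-dimethylbenzoate
Conditions: BnBr (1.05 equiv), KHCO3, DMF, rt
Reagents that add atoms: benzyl bromide, BrCc1ccccc1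
Why: Carboxylate SN2 alkylation; hydrogen carbonate deprotonates only the carboxylic acid, so the 4-OH stays free.

Step 5
Reactants: 6 butane-2,3-dione (biacetyl, 3 equiv); 7 tert-butyl (triphenylphosphoranylidene)acetate
Product: 8 tert-butyl (2E)-3-methyl-4-oxopent-2-enoate
Conditions: CH2Cl2, rt; chromatography
Reagents that add atoms: none
Why: Wittig olefination of an activated 1,2-diketone carbonyl by a stabilised ylide; the symmetric diketone removes any regiochemical question, its excess suppresses double olefination, and the E isomer (ester trans to acetyl) is expected to predominate, any Z isomer being removed by chromatography.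

Step 6
Reactants: 8 tert-butyl (2E)-3-methyl-4-oxopent-2-enoate
Product: 9 (2E)-3-methyl-4-oxopent-2-enoic acid
Conditions: TFA, CH2Cl2, rt
Reagents that add atoms: none
Why: Acidolysis of the tert-butyl ester with loss of isobutene; the E geometry is the thermodynamic one and the E acid cannot close to a hydroxybutenolide.

Step 7
Reactants: 5 benzyl 2-(benzyloxy)-4-hydroxy-3,6-dimethylbenzoate; 9 (2E)-3-methyl-4-oxopent-2-enoic acid
Product: 10 benzyl 2-(benzyloxy)-3,6-dimethyl-4-{[(2E)-3-methyl-4-oxopent-2-enoyl]oxy}benzoate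
Conditions: DCC, cat. DMAP, CH2Cl2, 0 °C to rt
Reagents that add atoms: none
Why: Steglich esterification of the one free phenol; it fixes the aryl ester on the CH end of the enoate without any regiochemical ambiguity.

Step 8
Reactants: 10 benzyl 2-(benzyloxy)-3,6-dimethyl-4-{[(2E)-3-methyl-4-oxopent-2-enoyl]oxy}benzoate
Product: 12 benzyl 2-(benzyloxy)-4-{[(2E)-5-diazo-3-methyl-4-oxopent-2-enoyl]oxy}-3,6-dimethylbenzoate, via trifluoroacetyl diketone 11 (not isolated)
Conditions: LiHMDS (1.1 equiv), THF, −78 °C; CF3CO2CH2CF3 (1.2 equiv), −78 °C; dilute HCl work-up; then MsN3 (1.5 equiv), Et3N, H2O (1 equiv), MeCN, rt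
Reagents that add atoms: methanesulfonyl azide, CS(=O)(=O)N=[N+]=[N-]; 2,2,2-trifluoroethyl trifluoroacetate, O=C(OCC(F)(F)F)C(F)(F)F (its CF3CO group is carried only in 11)
Why: Danheiser detrifluoroacetylative diazo transfer; kinetic deprotonation at the methyl ketone, Claisen acylation, and Regitz-type transfer of N2 with loss of the trifluoroacetyl group give the α'-diazo enone without diazomethane, which would cycloadd to the doubly activated alkene.

Step 9
Reactants: 13 chloroacetaldehyde dimethyl acetal (2-chloro-1,1-dimethoxyethane)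
Product: 16 tert-butyl[(3-methoxyprop-2-yn-1-yl)oxy]dimethylsilane, via lithium methoxyacetylide 14 (not isolated), via lithium 3-methoxyprop-2-yn-1-olate 15 (not isolated)
Conditions: Et2NH/n-BuLi (3 equiv LiNEt2), THF, −10 to 0 °C; (CH2O)n, 0 °C to rt; TBSCl, imidazole, DMF, 0 °C to rt; NaHCO3 work-up, Et3N-deactivated silica
Reagents that add atoms: formaldehyde (as paraformaldehyde), C=O; tert-butyldimethylsilyl chloride, CC(C)(C)[Si](C)(C)Cl
Why: Amide base removes HCl and MeOH from the chloroacetal and deprotonates the resulting methoxyacetylene; the acetylide adds to formaldehyde, and silylation of the alkoxide in the same flask avoids isolating the volatile, water-soluble and acid-sensitive ynol ether carbinol.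

Step 10
Reactants: 12 benzyl 2-(benzyloxy)-4-{[(2E)-5-diazo-3-methyl-4-oxopent-2-enoyl]oxy}-3,6-dimethylbenzoate; 16 tert-butyl[(3-methoxyprop-2-yn-1-yl)oxy]dimethylsilane (2–3 equiv)
Product: 20 benzyl 2-(benzyloxy)-4-{[3-(tert-butyldimethylsilyloxymethyl)-2-hydroxy-4-methoxy-6-methylbenzoyl]oxy}-3,6-dimethylbenzoate, via vinylketene 17 (not isolated), via vinylcyclobutenone 18 (not isolated), via dienylketene 19 (not isolated)
Conditions: hν (medium-pressure Hg lamp, Pyrex, λ > 300 nm), degassed ClCH2CH2Cl (0.05 M), rt; then 80 °C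
Reagents that add atoms: none
Why: Light absorbed only by the diazo enone expels N2 and triggers Wolff rearrangement with 1,2-shift of the alkenyl group to vinylketene 17, and the polarised ynol ether 16 then adds through its nucleophilic carbon (the one bearing CH2OTBS) to the ketene sp carbon in a regiospecific [2+2] cycloaddition to give the 3-methoxy-4-vinylcyclobutenone 18, forming C2–C3 and C4–C5 of ring A. On warming, 18 opens by conrotatory 4π-electrocyclic cleavage to dienylketene 19, and ring A is closed by a disrotatory 6π-electrocyclisation joining the ketene carbon (C2) to the enoate α-carbon (C1); tautomerisation of the cyclohexa-2,4-dienone gives the phenol, so the transient sp3 centres (C4 of 18, C1 of the dienone) are erased and no stereocentre needs control. The closest known reaction is the photochemical Danheiser benzannulation of α'-diazo enones with alkoxyalkynes, which gives resorcinol monoethers with this same free-OH/alkoxy relationship. The selectivity needed is regiochemical and is secured in two ways: the donor oxygen of 16 decides which alkyne carbon bonds to the ketene carbon, so OMe must end at C4 and the CH2O carbon at C3, and the 2E enoate holds the aryl ester trans to the ketene in 17 and outward in 19, which excludes oxa-6π closure to a 2-pyranone. The ester-bearing diazo enone is a new substrate for this known reaction; the acceptor should make 17 more electrophilic towards the ynol ether, Pyrex-filtered light is chosen to avoid photo-Fries rearrangement of the aryl esters and to limit E/Z photoisomerisation, and the methyl ynol ether has no β-hydrogen for retro-ene loss at 80 °C.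

Step 11
Reactants: 20 benzyl 2-(benzyloxy)-4-{[3-(tert-butyldimethylsilyloxymethyl)-2-hydroxy-4-methoxy-6-methylbenzoyl]oxy}-3,6-dimethylbenzoate
Product: 21 benzyl 2-(benzyloxy)-4-{[2-hydroxy-3-(hydroxymethyl)-4-methoxy-6-methylbenzoyl]oxy}-3,6-dimethylbenzoate
Conditions: HF·pyridine, THF/pyridine, 0 °C to rt
Reagents that add atoms: none
Why: Fluoride cleavage of the primary silyl ether under buffered, non-basic conditions, which should leave the depside ester, the benzyl ester and the benzyl ether untouched.

Step 12
Reactants: 21 benzyl 2-(benzyloxy)-4-{[2-hydroxy-3-(hydroxymethyl)-4-methoxy-6-methylbenzoyl]oxy}-3,6-dimethylbenzoate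
Product: 22 benzyl 2-(benzyloxy)-4-[(3-formyl-2-hydroxy-4-methoxy-6-methylbenzoyl)oxy]-3,6-dimethylbenzoate
Conditions: activated MnO2 (15 equiv), CH2Cl2, rt
Reagents that add atoms: none
Why: Manganese dioxide oxidation of a benzylic (salicyl-type) alcohol, which stops at the aldehyde and tolerates the chelated phenol and the esters.

Step 13
Reactants: 22 benzyl 2-(benzyloxy)-4-[(3-formyl-2-hydroxy-4-methoxy-6-methylbenzoyl)oxy]-3,6-dimethylbenzoate
Product: 23 baeomycesic acid
Conditions: H2 (1 atm), 10% Pd/C, EtOAc, rt, stopped after uptake of 2 equiv H2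
Reagents that add atoms: none
Why: Catalytic hydrogenolysis of the benzyl ester and the benzyl ether; the chelated, electron-rich aryl aldehyde and the aryl ester should survive under these mild conditions.

**Compound list**

1 | atraric acid (methyl 2,4-dihydroxy-3,6-dimethylbenzoate) | COC(=O)c1c(C)cc(O)c(C)c1O | starting material
2 | methyl 2-hydroxy-3,6-dimethyl-4-(tosyloxy)benzoate | COC(=O)c1c(C)cc(OS(=O)(=O)c2ccc(C)cc2)c(C)c1O | intermediate
3 | methyl 2-(benzyloxy)-3,6-dimethyl-4-(tosyloxy)benzoate | COC(=O)c1c(C)cc(OS(=O)(=O)c2ccc(C)cc2)c(C)c1OCc1ccccc1 | intermediate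
4 | 2-(benzyloxy)-4-hydroxy-3,6-dimethylbenzoic acid | Cc1cc(O)c(C)c(OCc2ccccc2)c1C(=O)O | intermediate
5 | benzyl 2-(benzyloxy)-4-hydroxy-3,6-dimethylbenzoate | Cc1cc(O)c(C)c(OCc2ccccc2)c1C(=O)OCc1ccccc1 | intermediate
6 | butane-2,3-dione (biacetyl) | CC(=O)C(C)=O | starting material
7 | tert-butyl (triphenylphosphoranylidene)acetate | CC(C)(C)OC(=O)C=P(c1ccccc1)(c1ccccc1)c1ccccc1 | starting material
8 | tert-butyl (2E)-3-methyl-4-oxopent-2-enoate | CC(=O)/C(C)=C/C(=O)OC(C)(C)C | intermediate
9 | (2E)-3-methyl-4-oxopent-2-enoic acid | CC(=O)/C(C)=C/C(=O)O | intermediate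
10 | benzyl 2-(benzyloxy)-3,6-dimethyl-4-{[(2E)-3-methyl-4-oxopent-2-enoyl]oxy}benzoate | CC(=O)/C(C)=C/C(=O)Oc1cc(C)c(C(=O)OCc2ccccc2)c(OCc2ccccc2)c1C | intermediate
11 | benzyl 2-(benzyloxy)-3,6-dimethyl-4-{[(2E)-7,7,7-trifluoro-3-methyl-4,6-dioxohept-2-enoyl]oxy}benzoate (trifluoroacetyl diketone) | O=C(CC(=O)/C(C)=C/C(=O)Oc1cc(C)c(C(=O)OCc2ccccc2)c(OCc2ccccc2)c1C)C(F)(F)F | intermediate (not isolated)
12 | benzyl 2-(benzyloxy)-4-{[(2E)-5-diazo-3-methyl-4-oxopent-2-enoyl]oxy}-3,6-dimethylbenzoate | [N-]=[N+]=CC(=O)/C(C)=C/C(=O)Oc1cc(C)c(C(=O)OCc2ccccc2)c(OCc2ccccc2)c1C | intermediate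
13 | chloroacetaldehyde dimethyl acetal (2-chloro-1,1-dimethoxyethane) | COC(CCl)OC | starting material
14 | lithium methoxyacetylide | [Li+].[C-]#COC | intermediate (not isolated)
15 | lithium 3-methoxyprop-2-yn-1-olate | [Li+].[O-]CC#COC | intermediate (not isolated)
16 | tert-butyl[(3-methoxyprop-2-yn-1-yl)oxy]dimethylsilane | COC#CCO[Si](C)(C)C(C)(C)C | intermediate
17 | benzyl 2-(benzyloxy)-3,6-dimethyl-4-{[(2E)-3-methyl-5-oxopenta-2,4-dienoyl]oxy}benzoate (vinylketene) | O=C=C/C(C)=C/C(=O)Oc1cc(C)c(C(=O)OCc2ccccc2)c(OCc2ccccc2)c1C | intermediate (not isolated)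
18 | benzyl 2-(benzyloxy)-4-{[(2E)-3-[3-(tert-butyldimethylsilyloxymethyl)-2-methoxy-4-oxocyclobut-2-en-1-yl]but-2-enoyl]oxy}-3,6-dimethylbenzoate (vinylcyclobutenone, racemic at the ring CH) | COC1=C(CO[Si](C)(C)C(C)(C)C)C(=O)C1/C(C)=C/C(=O)Oc1cc(C)c(C(=O)OCc2ccccc2)c(OCc2ccccc2)c1C | intermediate (not isolated)
19 | benzyl 2-(benzyloxy)-4-{[(2E,4E)-6-(tert-butyldimethylsilyloxymethyl)-5-methoxy-3-methyl-7-oxohepta-2,4,6-trienoyl]oxy}-3,6-dimethylbenzoate (dienylketene) | O=C=C(CO[Si](C)(C)C(C)(C)C)/C(OC)=C\C(C)=C\C(=O)Oc1cc(C)c(C(=O)OCc2ccccc2)c(OCc2ccccc2)c1C | intermediate (not isolated)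
20 | benzyl 2-(benzyloxy)-4-{[3-(tert-butyldimethylsilyloxymethyl)-2-hydroxy-4-methoxy-6-methylbenzoyl]oxy}-3,6-dimethylbenzoate | COc1cc(C)c(C(=O)Oc2cc(C)c(C(=O)OCc3ccccc3)c(OCc3ccccc3)c2C)c(O)c1CO[Si](C)(C)C(C)(C)C | intermediate
21 | benzyl 2-(benzyloxy)-4-{[2-hydroxy-3-(hydroxymethyl)-4-methoxy-6-methylbenzoyl]oxy}-3,6-dimethylbenzoate | COc1cc(C)c(C(=O)Oc2cc(C)c(C(=O)OCc3ccccc3)c(OCc3ccccc3)c2C)c(O)c1CO | intermediate
22 | benzyl 2-(benzyloxy)-4-[(3-formyl-2-hydroxy-4-methoxy-6-methylbenzoyl)oxy]-3,6-dimethylbenzoate | COc1cc(C)c(C(=O)Oc2cc(C)c(C(=O)OCc3ccccc3)c(OCc3ccccc3)c2C)c(O)c1C=O | intermediate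
23 | baeomycesic acid | COc1cc(C)c(C(=O)Oc2cc(C)c(C(=O)O)c(O)c2C)c(O)c1C=O | target

**Step count**

Total: 13 steps. Longest linear sequence: 10 steps (1, 2, 3, 4, 7, 8, 10, 11, 12, 13).

**Steps most likely to fail**

1. Step 10. The light may isomerise the enoate to the Z form before or after the Wolff rearrangement, after which the ester carbonyl can capture the ketene by oxa-6π closure. The electron-poor vinylketene may also dimerise or be trapped faster than it meets the ynol ether, and the aryl esters may undergo photo-Fries rearrangement. The fallback gives up the benzannulation and makes the depside bond by acylation; it sets out from 5 and returns to the route at 22. Commercial everninic acid (2-hydroxy-4-methoxy-6-methylbenzoic acid) would be alkylated with BnBr/KHCO3 in DMF to benzyl 2-hydroxy-4-methoxy-6-methylbenzoate F1. Rieche formylation ortho to the phenol at C3 (Cl2CHOMe, TiCl4, CH2Cl2, 0 °C) would give benzyl 3-formyl-2-hydroxy-4-methoxy-6-methylbenzoate F2, and hydrogenolysis (H2, Pd/C, EtOAc) would give 3-formyl-2-hydroxy-4-methoxy-6-methylbenzoic acid F3. Activation of F3 as its mixed trifluoroacetic anhydride (TFAA, toluene, rt) in the presence of 5 should acylate the free 4-OH of 5 and give 22, from which step 13 finishes the synthesis.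

2. Step 8. The aryl ester may be cleaved or transesterified by trifluoroethoxide or by aqueous triethylamine, and the ketone enolate may add in Michael fashion to the doubly activated alkene of a second molecule. The fallback forms the diazo group on a base-stable alkyl ester and installs the aryl ester last under neutral conditions; it sets out from 9 and returns at 12. Acid 9 would be esterified with 2-(trimethylsilyl)ethanol (DCC, DMAP) to 2-(trimethylsilyl)ethyl (2E)-3-methyl-4-oxopent-2-enoate F4. Trifluoroacetylation (LiHMDS, TFEA, THF, −78 °C) would give crude 2-(trimethylsilyl)ethyl (2E)-7,7,7-trifluoro-3-methyl-4,6-dioxohept-2-enoate F5, and diazo transfer (MsN3, Et3N, H2O, MeCN) would give 2-(trimethylsilyl)ethyl (2E)-5-diazo-3-methyl-4-oxopent-2-enoate F6. Fluoride (TBAF, THF, 0 °C) would release (2E)-5-diazo-3-methyl-4-oxopent-2-enoic acid F7, which would be coupled with 5 (DCC, DMAP, CH2Cl2, 0 °C) to give 12.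

3. Step 9. The threefold elimination may stop at the chlorovinyl ether stage, and the ynol ether may be hydrated or rearranged by traces of acid during isolation. The fallback generates the acetylide by a different, amine-free route; it does not use 13 but sets out from commercial trichloroethene and methanol, and rejoins the route at 14. Potassium methoxide (KH, MeOH, THF) and trichloroethene would give (E)-1,2-dichloro-1-methoxyethene F8, which with n-BuLi (2.2 equiv, THF, −78 to −40 °C) would give 14 by elimination and chlorine–lithium exchange. Paraformaldehyde and then TBSCl/imidazole, as in step 9, would give 16.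

**Further compounds**

F1 | step 10 | benzyl 2-hydroxy-4-methoxy-6-methylbenzoate | COc1cc(C)c(C(=O)OCc2ccccc2)c(O)c1
F2 | step 10 | benzyl 3-formyl-2-hydroxy-4-methoxy-6-methylbenzoate | COc1cc(C)c(C(=O)OCc2ccccc2)c(O)c1C=O
F3 | step 10 | 3-formyl-2-hydroxy-4-methoxy-6-methylbenzoic acid | COc1cc(C)c(C(=O)O)c(O)c1C=O
F4 | step 8 | 2-(trimethylsilyl)ethyl (2E)-3-methyl-4-oxopent-2-enoate | CC(=O)/C(C)=C/C(=O)OCC[Si](C)(C)C
F5 | step 8 | 2-(trimethylsilyl)ethyl (2E)-7,7,7-trifluoro-3-methyl-4,6-dioxohept-2-enoate | O=C(CC(=O)/C(C)=C/C(=O)OCC[Si](C)(C)C)C(F)(F)F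
F6 | step 8 | 2-(trimethylsilyl)ethyl (2E)-5-diazo-3-methyl-4-oxopent-2-enoate | [N-]=[N+]=CC(=O)/C(C)=C/C(=O)OCC[Si](C)(C)C
F7 | step 8 | (2E)-5-diazo-3-methyl-4-oxopent-2-enoic acid | [N-]=[N+]=CC(=O)/C(C)=C/C(=O)O
F8 | step 9 | (E)-1,2-dichloro-1-methoxyethene | CO/C(Cl)=C\Cl
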